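The pyranone is disconnected at C4a–C4 and C4–C3. One palladium-catalysed carbonylation unites a ring A aryl iodide, CO and the enolate of 2-methoxy-1-phenylethanone, giving directly the 2-methoxy-1,3-diketone that contains C4, C3–OMe, C2 and ring B. The step exploits two features: the C4 carbonyl lies between C4a and the methoxylated C3, and in ring A the iodinated carbon (future C4a) is flanked by a MOM ether (future O1, beside the CH2-bearing C8) and a benzyl ether (future 5-OH), so ring C can close only with the bridge at C8. The precursor is the MOM-protected ring D dihydrochalcone joined through CH2 to this iodinated ring; the iodine is introduced while that ring is still symmetric.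

Key step: step 9

Remark: the target has no stereocentre; the methoxylated carbon of the diketone is the only sp3 centre formed on the way, is enolisable, is left unassigned and disappears on ring closure. MOM = methoxymethyl; flavone numbering (O1, C2 to C8a) is used for rings A and C.

Step 1
Reactants: 1 2-methylbenzene-1,3,5-triol (2-methylphloroglucinol); 2 3-phenylpropanoyl chloride
Product: 3 1-(2,4,6-trihydroxy-3-methylphenyl)-3-phenylpropan-1-one
Conditions: AlCl3 (3.5 equiv), PhNO2–CH2Cl2, 0 → 50 °C; then ice/aq HCl
Reagents that add atoms: none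
Why: Friedel–Crafts acylation (any O-acyl ester should undergo Fries rearrangement under AlCl3) at one of the two equivalent free positions of the triol, and the first acyl group deactivates the ring against a second.

Step 2
Reactants: 3 1-(2,4,6-trihydroxy-3-methylphenyl)-3-phenylpropan-1-one
Product: 4 1-(2,6-dihydroxy-4-methoxy-3-methylphenyl)-3-phenylpropan-1-one
Conditions: Me2SO4 (1.0 equiv), K2CO3 (1.0 equiv), acetone, reflux
Reagents that add atoms: dimethyl sulfate, COS(=O)(=O)OC
Why: Williamson-type O-methylation with one equivalent of electrophile should go to the para hydroxyl, which is the most acidic (vinylogous acid) and not next to the carbonyl, whereas the two ortho hydroxyls are held back by hydrogen bonding to C=O.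

Step 3
Reactants: 5 2,4,6-trihydroxybenzaldehyde
Product: 6 4-(benzyloxy)-2,6-dihydroxybenzaldehyde
Conditions: BnBr (1.0 equiv), NaHCO3 (1.1 equiv), DMF, rt → 40 °C
Reagents that add atoms: benzyl bromide, BrCc1ccccc1
Why: Williamson etherification in which the weak base should ionise only the para hydroxyl (vinylogous carboxylic acid) while the ortho hydroxyls stay chelated to the formyl group, and the dipolar aprotic solvent favours O- over C-benzylation.

Step 4
Reactants: 6 4-(benzyloxy)-2,6-dihydroxybenzaldehyde
Product: 7 4-(benzyloxy)-2,6-dihydroxy-3-iodobenzaldehyde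
Conditions: NIS (1.0 equiv), DMF, 0 °C
Reagents that add atoms: N-iodosuccinimide, O=C1CCC(=O)N1I
Why: Electrophilic aromatic iodination of the activated ring, in which the two free positions of 6 are related by the mirror plane through C1 and C4 so that one equivalent of NIS can give only one mono-iodide, with iodine between a hydroxyl and the benzyloxy group, and which is done on the small aldehyde to avoid a late iodination next to the acid-sensitive diarylmethane.

Step 5
Reactants: 7 4-(benzyloxy)-2,6-dihydroxy-3-iodobenzaldehyde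
Product: 8 4-(benzyloxy)-3-iodo-2,6-bis(methoxymethoxy)benzaldehyde
Conditions: NaH (2.4 equiv), MOMCl (2.6 equiv), DMF, 0 °C → rt
Reagents that add atoms: chloromethyl methyl ether, COCCl
Why: O-alkylation of both sodium phenoxides by the small, reactive chloromethyl ether (acetal formation), with an aldehyde that has no α-hydrogen and is inert to NaH.

Step 6
Reactants: 8 4-(benzyloxy)-3-iodo-2,6-bis(methoxymethoxy)benzaldehyde
Product: 9 [4-(benzyloxy)-3-iodo-2,6-bis(methoxymethoxy)phenyl]methanol
Conditions: NaBH4, MeOH–THF, 0 °C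
Reagents that add atoms: none
Why: Borohydride reduction of the aldehyde, where capping of all three phenolic oxygens prevents collapse to an o-quinone methide so that the alcohol should be a storable benzylic electrophile, and where aryl iodide, acetals and benzyl ether are inert to NaBH4.

Step 7
Reactants: 4 1-(2,6-dihydroxy-4-methoxy-3-methylphenyl)-3-phenylpropan-1-one; 9 [4-(benzyloxy)-3-iodo-2,6-bis(methoxymethoxy)phenyl]methanol
Product: 10 1-[3-{[4-(benzyloxy)-3-iodo-2,6-bis(methoxymethoxy)phenyl]methyl}-2,6-dihydroxy-4-methoxy-5-methylphenyl]-3-phenylpropan-1-one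
Conditions: TsOH·H2O (5 mol %), CH2Cl2, −10 → 0 °C, slow addition of 9 to 4 (1.5 equiv)
Reagents that add atoms: none
Why: Friedel–Crafts benzylation in which catalytic acid ionises 9 to a benzyl cation stabilised by three alkoxy groups that attacks the only unsubstituted ring carbon of 4 (ortho to OH and OMe, para to the second OH), while reversible O-benzylation funnels to the C-benzyl product and the excess of 4 with slow addition of 9 keeps the cation away from the one remaining CH of the iodinated ring.

Step 8
Reactants: 10 1-[3-{[4-(benzyloxy)-3-iodo-2,6-bis(methoxymethoxy)phenyl]methyl}-2,6-dihydroxy-4-methoxy-5-methylphenyl]-3-phenylpropan-1-one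
Product: 11 1-[3-{[4-(benzyloxy)-3-iodo-2,6-bis(methoxymethoxy)phenyl]methyl}-4-methoxy-2,6-bis(methoxymethoxy)-5-methylphenyl]-3-phenylpropan-1-one
Conditions: NaH (2.5 equiv), MOMCl (3.0 equiv), DMF, 0 °C → rt
Reagents that add atoms: chloromethyl methyl ether, COCCl
Why: Phenoxide O-alkylation of the two chelated hydroxyls, which NaH deprotonates far faster than it enolises the hindered ketone, and which would also restore any MOM group lost in step 7.

Step 9
Reactants: 11 1-[3-{[4-(benzyloxy)-3-iodo-2,6-bis(methoxymethoxy)phenyl]methyl}-4-methoxy-2,6-bis(methoxymethoxy)-5-methylphenyl]-3-phenylpropan-1-one; 12 carbon monoxide; 13 2-methoxy-1-phenylethan-1-one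
Product: 16 1-[6-(benzyloxy)-3-{[6-methoxy-2,4-bis(methoxymethoxy)-5-methyl-3-(3-phenylpropanoyl)phenyl]methyl}-2,4-bis(methoxymethoxy)phenyl]-2-methoxy-3-phenylpropane-1,3-dione, via sodium 2-methoxy-1-phenylethen-1-olate 14 (not isolated), via sodium diketonate 15 (not isolated)
Conditions: 13 (2.6 equiv), NaN(SiMe3)2 (2.5 equiv), THF, −78 → 0 °C; then 11, Pd(OAc)2 (5 mol %), Xantphos (7.5 mol %), CO (1 atm), THF–dioxane, 70 °C; AcOH quench at 0 °C
Reagents that add atoms: none
Why: Zerovalent palladium, formed in situ from Pd(OAc)2 and Xantphos, inserts into the C–I bond of 11, CO insertion gives an aroyl complex of divalent palladium (C4a–C4), enolate 14 replaces iodide at the metal and C–C reductive elimination forms C4–C3. The closest known reaction is the palladium-catalysed carbonylative α-arylation of ketones with aryl iodides to 1,3-diketones. No ring closes here; the methoxylated carbon arises as an enolisable centre that is not controlled, and the product is held as diketonate 15, which consumes the second equivalent of 14 and shields the diketone from further acylation. Carbonylation must outrun direct α-arylation, which the two ortho substituents on the aryl palladium species and the wide bite angle of Xantphos should secure by favouring CO insertion over enolate coupling at the crowded aryl–metal bond. The enolate of 13 must outcompete that of the ring D ketone: 13 is the more acidic ketone (α-oxygen, conjugated benzoyl), it is preformed with slightly less than one equivalent of amide so that no stronger base remains, and the ring D carbonyl is twisted out of conjugation between two ortho MOM ethers. The place of iodine, between the MOM ether and the benzyl ether, fixes C4 on the future C4a.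

Step 10
Reactants: 16 1-[6-(benzyloxy)-3-{[6-methoxy-2,4-bis(methoxymethoxy)-5-methyl-3-(3-phenylpropanoyl)phenyl]methyl}-2,4-bis(methoxymethoxy)phenyl]-2-methoxy-3-phenylpropane-1,3-dione
Product: 19 5-(benzyloxy)-8-{[2,4-dihydroxy-6-methoxy-5-methyl-3-(3-phenylpropanoyl)phenyl]methyl}-7-hydroxy-3-methoxy-2-phenyl-4H-chromen-4-one, via tetraphenol diketone 17 (not isolated), via hydroxyflavanone hemiketal 18 (not isolated)
Conditions: HCl (3 M aq), MeOH–THF (1:1), 60 °C
Reagents that add atoms: none
Why: Acid-catalysed acetal solvolysis frees the four phenols (17), the one hydroxyl ortho to the aroyl group (the other ortho oxygen stays benzylated) adds 6-exo-trig to the benzoyl carbonyl (hemiketal 18, transient C2 and C3 centres uncontrolled) and dehydration aromatises the pyranone, which is the cyclodehydration that ends a Baker–Venkataraman flavone synthesis and can place the CH2 only at C8.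

Step 11
Reactants: 19 5-(benzyloxy)-8-{[2,4-dihydroxy-6-methoxy-5-methyl-3-(3-phenylpropanoyl)phenyl]methyl}-7-hydroxy-3-methoxy-2-phenyl-4H-chromen-4-one
Product: 20 8-{[2,4-dihydroxy-6-methoxy-5-methyl-3-(3-phenylpropanoyl)phenyl]methyl}-5,7-dihydroxy-3-methoxy-2-phenyl-4H-chromen-4-one (target)
Conditions: H2 (1 atm), 10% Pd/C, EtOAc–MeOH, rt
Reagents that add atoms: none
Why: Catalytic hydrogenolysis of the benzyl aryl ether, under which the tetrasubstituted chromone double bond, the two chelated aryl ketones and the diarylmethane should not be reduced at ambient pressure and temperature.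

Compound list
1 | 2-methylbenzene-1,3,5-triol (2-methylphloroglucinol) | Cc1c(O)cc(O)cc1O | starting material
2 | 3-phenylpropanoyl chloride | O=C(Cl)CCc1ccccc1 | starting material
3 | 1-(2,4,6-trihydroxy-3-methylphenyl)-3-phenylpropan-1-one | Cc1c(O)cc(O)c(C(=O)CCc2ccccc2)c1O | intermediate
4 | 1-(2,6-dihydroxy-4-methoxy-3-methylphenyl)-3-phenylpropan-1-one | COc1cc(O)c(C(=O)CCc2ccccc2)c(O)c1C | intermediate
5 | 2,4,6-trihydroxybenzaldehyde | O=Cc1c(O)cc(O)cc1O | starting material
6 | 4-(benzyloxy)-2,6-dihydroxybenzaldehyde | O=Cc1c(O)cc(OCc2ccccc2)cc1O | intermediate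
7 | 4-(benzyloxy)-2,6-dihydroxy-3-iodobenzaldehyde | O=Cc1c(O)cc(OCc2ccccc2)c(I)c1O | intermediate
8 | 4-(benzyloxy)-3-iodo-2,6-bis(methoxymethoxy)benzaldehyde | O=Cc1c(OCOC)cc(OCc2ccccc2)c(I)c1OCOC | intermediate
9 | [4-(benzyloxy)-3-iodo-2,6-bis(methoxymethoxy)phenyl]methanol | OCc1c(OCOC)cc(OCc2ccccc2)c(I)c1OCOC | intermediate
10 | 1-[3-{[4-(benzyloxy)-3-iodo-2,6-bis(methoxymethoxy)phenyl]methyl}-2,6-dihydroxy-4-methoxy-5-methylphenyl]-3-phenylpropan-1-one | COc1c(C)c(O)c(C(=O)CCc2ccccc2)c(O)c1Cc1c(OCOC)c(I)c(OCc2ccccc2)cc1OCOC | intermediate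
11 | 1-[3-{[4-(benzyloxy)-3-iodo-2,6-bis(methoxymethoxy)phenyl]methyl}-4-methoxy-2,6-bis(methoxymethoxy)-5-methylphenyl]-3-phenylpropan-1-one | COc1c(C)c(OCOC)c(C(=O)CCc2ccccc2)c(OCOC)c1Cc1c(OCOC)c(I)c(OCc2ccccc2)cc1OCOC | intermediate
12 | carbon monoxide | [C-]#[O+] | starting material
13 | 2-methoxy-1-phenylethan-1-one | COCC(=O)c1ccccc1 | starting material
14 | sodium 2-methoxy-1-phenylethen-1-olate (enolate geometry unassigned) | [Na+].[O-]C(=COC)c1ccccc1 | intermediate (not isolated)
15 | sodium enolate of diketone 16 (enolate geometry unassigned) | COc1c(C)c(OCOC)c(C(=O)CCc2ccccc2)c(OCOC)c1Cc1c(OCOC)c(C(=O)C(OC)=C([O-])c2ccccc2)c(OCc2ccccc2)cc1OCOC.[Na+] | intermediate (not isolated)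
16 | 1-[6-(benzyloxy)-3-{[6-methoxy-2,4-bis(methoxymethoxy)-5-methyl-3-(3-phenylpropanoyl)phenyl]methyl}-2,4-bis(methoxymethoxy)phenyl]-2-methoxy-3-phenylpropane-1,3-dione (C2 of the dione unassigned) | COc1c(C)c(OCOC)c(C(=O)CCc2ccccc2)c(OCOC)c1Cc1c(OCOC)c(C(=O)C(OC)C(=O)c2ccccc2)c(OCc2ccccc2)cc1OCOC | intermediate
17 | 1-[6-(benzyloxy)-3-{[2,4-dihydroxy-6-methoxy-5-methyl-3-(3-phenylpropanoyl)phenyl]methyl}-2,4-dihydroxyphenyl]-2-methoxy-3-phenylpropane-1,3-dione | COc1c(C)c(O)c(C(=O)CCc2ccccc2)c(O)c1Cc1c(O)c(C(=O)C(OC)C(=O)c2ccccc2)c(OCc2ccccc2)cc1O | intermediate (not isolated)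
18 | 5-(benzyloxy)-8-{[2,4-dihydroxy-6-methoxy-5-methyl-3-(3-phenylpropanoyl)phenyl]methyl}-2,7-dihydroxy-3-methoxy-2-phenyl-2,3-dihydro-4H-chromen-4-one (C2, C3 unassigned) | COc1c(C)c(O)c(C(=O)CCc2ccccc2)c(O)c1Cc1c(O)cc(OCc2ccccc2)c2c1OC(O)(c1ccccc1)C(OC)C2=O | intermediate (not isolated)
19 | 5-(benzyloxy)-8-{[2,4-dihydroxy-6-methoxy-5-methyl-3-(3-phenylpropanoyl)phenyl]methyl}-7-hydroxy-3-methoxy-2-phenyl-4H-chromen-4-one | COc1c(C)c(O)c(C(=O)CCc2ccccc2)c(O)c1Cc1c(O)cc(OCc2ccccc2)c2c(=O)c(OC)c(-c3ccccc3)oc12 | intermediate
20 | 8-{[2,4-dihydroxy-6-methoxy-5-methyl-3-(3-phenylpropanoyl)phenyl]methyl}-5,7-dihydroxy-3-methoxy-2-phenyl-4H-chromen-4-one | COc1c(C)c(O)c(C(=O)CCc2ccccc2)c(O)c1Cc1c(O)cc(O)c2c(=O)c(OC)c(-c3ccccc3)oc12 | target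

Total step count: 11. Longest linear sequence: 9 steps (steps 3 to 11, from 5 to 20); steps 1 and 2 form the second branch, which joins in step 7.

Steps most likely to fail

Step 9. The risks are slow oxidative addition at the doubly ortho-substituted iodide under CO, coupling without CO uptake, or proton transfer to the ring D ketone followed by acylation of the wrong enolate. The fallback builds the C4 chain stepwise with known reactions and sets out from iodide 11. Palladium-catalysed reductive carbonylation (Pd(OAc)2, 1,3-bis(diphenylphosphino)propane, CO, Et3SiH, Na2CO3, DMF, 80 °C) should give the aryl aldehyde F1. Ketone 13 is converted with LiN(i-Pr)2 in THF at −78 °C into lithium 2-methoxy-1-phenylethen-1-olate F2, which should add to F1 at that temperature without touching the hindered ring D ketone. This gives the β-hydroxy ketone F3 as a diastereomer mixture. Dess–Martin oxidation of F3 converges on diketone 16, where the route is rejoined.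

Step 7. The risks are self-condensation of the benzyl cation on the remaining CH of its own ring, acetal exchange between the benzylic position and a neighbouring MOM group, or loss of MOM groups under the acid. The fallback makes the bridge under neutral conditions and sets out from iodo aldehyde 7 together with ketone 4. Reductive amination of 7 with morpholine (NaBH(OAc)3, 1,2-dichloroethane, rt) should give the Mannich base 5-(benzyloxy)-4-iodo-2-(morpholin-4-ylmethyl)benzene-1,3-diol F4. Heating F4 with excess 4 in dioxane should expel morpholine to the o-quinone methide F5, which ring D captures at its only free carbon to give the tetraphenol 1-[3-{[4-(benzyloxy)-2,6-dihydroxy-3-iodophenyl]methyl}-2,6-dihydroxy-4-methoxy-5-methylphenyl]-3-phenylpropan-1-one F6. Exhaustive MOM protection of F6 (NaH, MOMCl, DMF) rejoins the route at 11.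

Step 3. The risks are spread of O-benzylation over the three hydroxyls, over-alkylation, or C-benzylation of the phloroglucinol anion. The fallback replaces selective alkylation by selective dealkylation and sets out from 5. Exhaustive benzylation (BnBr, K2CO3, DMF) should give 2,4,6-tris(benzyloxy)benzaldehyde F7. Chelation-directed cleavage of the two benzyl ethers ortho to the formyl group (MgBr2·OEt2, toluene–Et2O, reflux) leaves the para ether and rejoins the route at 6.

Further compounds
F1 | step 9 | 6-(benzyloxy)-3-{[6-methoxy-2,4-bis(methoxymethoxy)-5-methyl-3-(3-phenylpropanoyl)phenyl]methyl}-2,4-bis(methoxymethoxy)benzaldehyde | COc1c(C)c(OCOC)c(C(=O)CCc2ccccc2)c(OCOC)c1Cc1c(OCOC)c(C=O)c(OCc2ccccc2)cc1OCOC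
F2 | step 9 | lithium 2-methoxy-1-phenylethen-1-olate | [Li+].[O-]C(=COC)c1ccccc1
F3 | step 9 | 3-[6-(benzyloxy)-3-{[6-methoxy-2,4-bis(methoxymethoxy)-5-methyl-3-(3-phenylpropanoyl)phenyl]methyl}-2,4-bis(methoxymethoxy)phenyl]-3-hydroxy-2-methoxy-1-phenylpropan-1-one (diastereomer mixture, unassigned) | COc1c(C)c(OCOC)c(C(=O)CCc2ccccc2)c(OCOC)c1Cc1c(OCOC)c(C(O)C(OC)C(=O)c2ccccc2)c(OCc2ccccc2)cc1OCOC
F4 | step 7 | 5-(benzyloxy)-4-iodo-2-(morpholin-4-ylmethyl)benzene-1,3-diol | Oc1cc(OCc2ccccc2)c(I)c(O)c1CN1CCOCC1
F5 | step 7 | 3-(benzyloxy)-5-hydroxy-2-iodo-6-methylidenecyclohexa-2,4-dien-1-one | C=C1C(=O)C(I)=C(OCc2ccccc2)C=C1O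
F6 | step 7 | 1-[3-{[4-(benzyloxy)-2,6-dihydroxy-3-iodophenyl]methyl}-2,6-dihydroxy-4-methoxy-5-methylphenyl]-3-phenylpropan-1-one | COc1c(C)c(O)c(C(=O)CCc2ccccc2)c(O)c1Cc1c(O)c(I)c(OCc2ccccc2)cc1O
F7 | step 3 | 2,4,6-tris(benzyloxy)benzaldehyde | O=Cc1c(OCc2ccccc2)cc(OCc2ccccc2)cc1OCc1ccccc1
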